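**Retrosynthetic overview**
1. Target 14 ⇐ one BCl3 unmasking (5‑OMe, 6‑OBn, 3'‑OiPr) of the protected trans‑3‑methoxyflavanone 13.
2. 13 ⇐ enantioselective 6‑endo oxa‑Michael closure of the 2'‑hydroxy‑α‑methoxychalcone 12; this is the only ring formed (both benzene rings are bought), C2 is set by the catalyst and C3 by thermodynamic trans protonation.
3. 12 ⇐ C3–C4 bond: α‑lithiated enol ether 9 (a 1‑methoxyvinyl acyl‑anion equivalent whose OMe is kept as the 3‑OMe) adds to salicylaldehyde 4, then the carbinol is oxidised.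
4. 9 ⇐ Wittig methoxymethylenation of aldehyde 5; 4 ⇐ Baeyer–Villiger oxidation and ortho‑formylation of the symmetric aldehyde 1.

Assumption: 4‑(benzyloxy)‑3,5‑dimethoxybenzaldehyde and 3‑isopropoxy‑4‑methoxybenzaldehyde are bought as catalogue compounds (each is otherwise one O‑alkylation from syringaldehyde or isovanillin).

**Route**

Step 1
Reactants: 1 4‑(benzyloxy)‑3,5‑dimethoxybenzaldehyde
Product: 3 4‑(benzyloxy)‑3,5‑dimethoxyphenol, via aryl formate 2 (not isolated)
Conditions: mCPBA (1.3 equiv), CH2Cl2, 0 °C → rt; then K2CO3 (cat.), MeOH, rt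
Reagents that add atoms: mCPBA, OOC(=O)c1cccc(Cl)c1
Why: Baeyer–Villiger oxidation of an electron‑rich benzaldehyde goes by aryl migration to the formate, which base‑catalysed methanolysis cleaves to the phenol; no stereocentre is formed.

Step 2
Reactants: 3 4‑(benzyloxy)‑3,5‑dimethoxyphenol
Product: 4 3‑(benzyloxy)‑6‑hydroxy‑2,4‑dimethoxybenzaldehyde
Conditions: MgCl2, Et3N, (CH2O)n, MeCN, reflux; aq. HCl work‑up
Reagents that add atoms: paraformaldehyde (as formaldehyde), C=O
Why: Casnati–Skattebøl ortho‑formylation: the magnesium phenoxide delivers formaldehyde only ortho to OH (the two ortho sites of 3 are equivalent by symmetry) and a second formaldehyde oxidises the hydroxymethyl intermediate to the aldehyde; the ethers are inert and no stereocentre is formed.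

Step 3
Reactants: 5 3‑isopropoxy‑4‑methoxybenzaldehyde; 6 (methoxymethyl)triphenylphosphonium chloride
Product: 8 2‑isopropoxy‑1‑methoxy‑4‑(2‑methoxyethenyl)benzene (E/Z mixture), via phosphonium ylide 7 (not isolated)
Conditions: KOtBu (1.3 equiv), THF, 0 °C → rt
Reagents that add atoms: (methoxymethyl)triphenylphosphonium chloride (compound 6), COC[P+](c1ccccc1)(c1ccccc1)c1ccccc1.[Cl-]
Why: Wittig methoxymethylenation of an aromatic aldehyde gives the enol ether; the E/Z ratio (about 1:1) is not critical because the alkene geometry is corrected in step 5, and no stereocentre is formed.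

Step 4 (key C3–C4 bond)
Reactants: 8 2‑isopropoxy‑1‑methoxy‑4‑(2‑methoxyethenyl)benzene; 4 3‑(benzyloxy)‑6‑hydroxy‑2,4‑dimethoxybenzaldehyde
Product: 10 1‑[3‑(benzyloxy)‑6‑hydroxy‑2,4‑dimethoxyphenyl]‑3‑(3‑isopropoxy‑4‑methoxyphenyl)‑2‑methoxyprop‑2‑en‑1‑ol (racemic; mainly Z), via α‑lithiated enol ether 9 (not isolated)
Conditions: 8 (3 equiv), t‑BuLi (2.2 equiv), THF, −78 → −40 °C; then 4 (1 equiv), −78 → −30 °C; cold aq. NH4Cl; crude 10 used at once
Reagents that add atoms: none
Why: Proposed new method: the methoxy oxygen directs t‑BuLi to the geminal vinylic C–H (kinetically more acidic than the anisole‑type ring C–H at low temperature, and this fragment carries no benzylic ether), giving a configurationally stable 1‑methoxyvinyllithium whose carbon (future C3, normally an oxocarbenium‑type electrophile) adds 1,2 to the aldehyde carbon (future C4) after one equivalent has deprotonated the phenol; the closest known reaction type is α‑lithiation of methyl vinyl ether and (Z)‑1‑alkoxyalkenes and their addition to aldehydes as acyl‑anion equivalents, except that the enol ether is kept as the 3‑OMe instead of being hydrolysed, and the racemic carbinol centre is erased in step 5.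

Step 5
Reactants: 10 1‑[3‑(benzyloxy)‑6‑hydroxy‑2,4‑dimethoxyphenyl]‑3‑(3‑isopropoxy‑4‑methoxyphenyl)‑2‑methoxyprop‑2‑en‑1‑ol
Product: 12 (2Z)‑1‑[3‑(benzyloxy)‑6‑hydroxy‑2,4‑dimethoxyphenyl]‑3‑(3‑isopropoxy‑4‑methoxyphenyl)‑2‑methoxyprop‑2‑en‑1‑one, via E/Z enone mixture 11 (not isolated)
Conditions: activated MnO2 (15 equiv), CH2Cl2, 0 °C → rt; filter; then I2 (2 mol %), CH2Cl2, rt, ambient light
Reagents that add atoms: none
Why: Manganese dioxide oxidation of a doubly activated (benzylic and allylic) alcohol is fast under neutral conditions that spare the phenol and the enol ether, and iodine‑catalysed equilibration funnels any E isomer into the more stable Z enone (aryl trans to the aroyl group); the carbinol stereocentre disappears.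

Step 6
Reactants: 12 (2Z)‑1‑[3‑(benzyloxy)‑6‑hydroxy‑2,4‑dimethoxyphenyl]‑3‑(3‑isopropoxy‑4‑methoxyphenyl)‑2‑methoxyprop‑2‑en‑1‑one
Product: 13 (2R,3R)‑6‑(benzyloxy)‑2‑(3‑isopropoxy‑4‑methoxyphenyl)‑3,5,7‑trimethoxy‑2,3‑dihydro‑4H‑chromen‑4‑one (2,3‑trans)
Conditions: quinidine‑ or quinine‑derived 3,5‑bis(trifluoromethyl)phenyl thiourea (10 mol %; the pseudo‑enantiomer that gives the 2R series, chosen on a first analytical run), toluene, −20 °C; stopped at full conversion
Reagents that add atoms: none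
Why: Proposed new method: the quinuclidine nitrogen activates the 2'‑OH while the thiourea binds the enone carbonyl, so the phenoxide adds to one face of C2 in a 6‑endo oxa‑Michael addition and the resulting enol is protonated and equilibrated by the same base to the diequatorial 2,3‑trans isomer, giving 2R,3R; the closest known reaction type is the cinchona‑thiourea catalysed asymmetric cyclisation of 2'‑hydroxychalcones and α‑acyl chalcones to flavanones.

Step 7
Reactants: 13 (2R,3R)‑6‑(benzyloxy)‑2‑(3‑isopropoxy‑4‑methoxyphenyl)‑3,5,7‑trimethoxy‑2,3‑dihydro‑4H‑chromen‑4‑one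
Product: 14 (2R,3R)‑5,6‑dihydroxy‑2‑(3‑hydroxy‑4‑methoxyphenyl)‑3,7‑dimethoxy‑2,3‑dihydro‑4H‑chromen‑4‑one (CNP0393633.1)
Conditions: BCl3 (8 equiv), C6HMe5 (3 equiv), CH2Cl2, −78 → 0 °C; aqueous work‑up
Reagents that add atoms: none
Why: Boron trichloride ether cleavage removes the 5‑OMe selectively through the six‑membered boron chelate with the C4 carbonyl, cleaves the benzyl ether (cation trapped by pentamethylbenzene) and cleaves the secondary isopropyl ether much faster than the unchelated 3‑, 7‑ and 4'‑methyl ethers, while the base‑free medium leaves the already thermodynamic trans C2/C3 pair unchanged.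

**Compound list**
1 | 4‑(benzyloxy)‑3,5‑dimethoxybenzaldehyde | O=Cc1cc(OC)c(OCc2ccccc2)c(OC)c1 | starting material
2 | 4‑(benzyloxy)‑3,5‑dimethoxyphenyl formate | O=COc1cc(OC)c(OCc2ccccc2)c(OC)c1 | intermediate
3 | 4‑(benzyloxy)‑3,5‑dimethoxyphenol | Oc1cc(OC)c(OCc2ccccc2)c(OC)c1 | intermediate
4 | 3‑(benzyloxy)‑6‑hydroxy‑2,4‑dimethoxybenzaldehyde | O=Cc1c(O)cc(OC)c(OCc2ccccc2)c1OC | intermediate
5 | 3‑isopropoxy‑4‑methoxybenzaldehyde | O=Cc1ccc(OC)c(OC(C)C)c1 | starting material
6 | (methoxymethyl)triphenylphosphonium chloride | COC[P+](c1ccccc1)(c1ccccc1)c1ccccc1.[Cl-] | starting material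
7 | (methoxymethylidene)triphenylphosphorane | COC=P(c1ccccc1)(c1ccccc1)c1ccccc1 | intermediate
8 | 2‑isopropoxy‑1‑methoxy‑4‑(2‑methoxyethenyl)benzene, E/Z mixture | COC=Cc1ccc(OC)c(OC(C)C)c1 | intermediate
9 | [2‑(3‑isopropoxy‑4‑methoxyphenyl)‑1‑methoxyethenyl]lithium | [Li]C(OC)=Cc1ccc(OC)c(OC(C)C)c1 | intermediate
10 | 1‑[3‑(benzyloxy)‑6‑hydroxy‑2,4‑dimethoxyphenyl]‑3‑(3‑isopropoxy‑4‑methoxyphenyl)‑2‑methoxyprop‑2‑en‑1‑ol, racemic, mainly Z | COC(=Cc1ccc(OC)c(OC(C)C)c1)C(O)c1c(O)cc(OC)c(OCc2ccccc2)c1OC | intermediate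
11 | 1‑[3‑(benzyloxy)‑6‑hydroxy‑2,4‑dimethoxyphenyl]‑3‑(3‑isopropoxy‑4‑methoxyphenyl)‑2‑methoxyprop‑2‑en‑1‑one, E/Z mixture | COC(=Cc1ccc(OC)c(OC(C)C)c1)C(=O)c1c(O)cc(OC)c(OCc2ccccc2)c1OC | intermediate
12 | (2Z)‑1‑[3‑(benzyloxy)‑6‑hydroxy‑2,4‑dimethoxyphenyl]‑3‑(3‑isopropoxy‑4‑methoxyphenyl)‑2‑methoxyprop‑2‑en‑1‑one | CO/C(=C\c1ccc(OC)c(OC(C)C)c1)C(=O)c1c(O)cc(OC)c(OCc2ccccc2)c1OC | intermediate
13 | (2R,3R)‑6‑(benzyloxy)‑2‑(3‑isopropoxy‑4‑methoxyphenyl)‑3,5,7‑trimethoxy‑2,3‑dihydro‑4H‑chromen‑4‑one | COc1ccc([C@H]2Oc3cc(OC)c(OCc4ccccc4)c(OC)c3C(=O)[C@@H]2OC)cc1OC(C)C | intermediate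
14 | (2R,3R)‑5,6‑dihydroxy‑2‑(3‑hydroxy‑4‑methoxyphenyl)‑3,7‑dimethoxy‑2,3‑dihydro‑4H‑chromen‑4‑one | COc1ccc([C@H]2Oc3cc(OC)c(O)c(O)c3C(=O)[C@@H]2OC)cc1O | target

**Step count and risks**
Total steps: 7. Longest linear sequence: 6 (steps 1, 2, 4, 5, 6, 7).

Step 4 is the most likely to fail: the α‑lithiation of 8 may be accompanied by ring metalation, carbolithiation or loss of LiOMe to the arylacetylene. The fallback sets out from 4 and makes the same C3–C4 bond with an sp3 α‑alkoxy carbanion. Methoxymethyllithium (from tributyl(methoxymethyl)stannane and n‑BuLi, THF, −78 °C, 2.2 equiv) adds to 4 to give racemic 1‑[3‑(benzyloxy)‑6‑hydroxy‑2,4‑dimethoxyphenyl]‑2‑methoxyethan‑1‑ol F1. MnO2 in CH2Cl2 oxidises this to 1‑[3‑(benzyloxy)‑6‑hydroxy‑2,4‑dimethoxyphenyl]‑2‑methoxyethan‑1‑one F2. Claisen–Schmidt condensation of F2 with aldehyde 5 (KOH, EtOH, rt) then gives the Z enone directly, so the route is rejoined at 12 and step 3 is not needed.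

Step 5 is at risk because carbinol 10 is a very electron‑rich ortho‑hydroxybenzylic, allylic alcohol that may ionise (quinone methide or 2H‑chromene formation) before it is oxidised. The fallback sets out from 4 and avoids the alcohol oxidation level. Pinnick oxidation (NaClO2, NaH2PO4, 2‑methyl‑2‑butene, t‑BuOH/H2O) gives 3‑(benzyloxy)‑6‑hydroxy‑2,4‑dimethoxybenzoic acid F3. Acetone/TFAA/TFA closes this to 6‑(benzyloxy)‑5,7‑dimethoxy‑2,2‑dimethyl‑4H‑1,3‑benzodioxin‑4‑one F4. Vinyllithium 9 (1.2 equiv, THF, −78 °C) adds once to the lactone carbonyl of F4, and the tetrahedral intermediate collapses with loss of acetone to the phenoxide of the enone. After the same iodine equilibration the route is rejoined at 12 with no oxidation step.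

Step 6 is at risk because the α‑methoxy enone is a less activated acceptor than those used in known asymmetric flavanone cyclisations, and the ee can erode by retro‑oxa‑Michael reaction. The fallback sets out from 12 and gives up catalyst control. Cyclisation with NaOAc in refluxing EtOH gives the racemic trans flavanone, that is 13 together with (2S,3S)‑6‑(benzyloxy)‑2‑(3‑isopropoxy‑4‑methoxyphenyl)‑3,5,7‑trimethoxy‑2,3‑dihydro‑4H‑chromen‑4‑one F5. The two are separated by preparative chiral SFC, and F5 is recycled by base‑induced ring opening and re‑closure. The route is rejoined at 13.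

**Further compounds**
F1 | step 4 | 1‑[3‑(benzyloxy)‑6‑hydroxy‑2,4‑dimethoxyphenyl]‑2‑methoxyethan‑1‑ol (racemic) | COCC(O)c1c(O)cc(OC)c(OCc2ccccc2)c1OC
F2 | step 4 | 1‑[3‑(benzyloxy)‑6‑hydroxy‑2,4‑dimethoxyphenyl]‑2‑methoxyethan‑1‑one | COCC(=O)c1c(O)cc(OC)c(OCc2ccccc2)c1OC
F3 | step 5 | 3‑(benzyloxy)‑6‑hydroxy‑2,4‑dimethoxybenzoic acid | OC(=O)c1c(O)cc(OC)c(OCc2ccccc2)c1OC
F4 | step 5 | 6‑(benzyloxy)‑5,7‑dimethoxy‑2,2‑dimethyl‑4H‑1,3‑benzodioxin‑4‑one | CC1(C)OC(=O)c2c(OC)c(OCc3ccccc3)c(OC)cc2O1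
F5 | step 6 | (2S,3S)‑6‑(benzyloxy)‑2‑(3‑isopropoxy‑4‑methoxyphenyl)‑3,5,7‑trimethoxy‑2,3‑dihydro‑4H‑chromen‑4‑one | COc1ccc([C@@H]2Oc3cc(OC)c(OCc4ccccc4)c(OC)c3C(=O)[C@H]2OC)cc1OC(C)C
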